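**Retrosynthetic overview**

1. Target 23 comes from acid 22 by MOM removal and 22 from thioester 21 by hydrolysis; the C3 methyl group is set by CuBr/Josiphos-catalysed MeMgBr addition to enethioate 20, which is grown from the ester arm through aldehyde 19 and a Wittig reaction.
2. The C6–C7 bond is made by nickel-catalysed decarboxylative alkenylation of the acid arm (phthalimide ester 14 with the isobutenylzinc reagent from 15), giving 18.
3. The plan rests on chain C5: it carries furan C3 and two CH2 groups (C4 and C6) that differ only further out, so it is the central carbon of a 3-(furan-3-yl)glutarate. Hydrolase monohydrolysis of prochiral diester 12 to half-ester 13 fixes this centre and tells the two arms apart.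
4. Diester 12 comes from aldehyde 8 and two molecules of dimethyl malonate (Knoevenagel–Michael, double Krapcho); 8 comes from ester 6, made by Suzuki coupling of bromofuroate 5 with boronate 4 (from bromohydroquinone 1).
5. No ring is built: the benzene ring (from 1) and the furan ring (from 5) are bought and joined first through the furan C5–aryl C1 bond.

Key step: step 8

Assumption 1: α-chymotrypsin is taken to cleave the pro-S ester arm of 12, as it does with dimethyl 3-arylglutarates, so that the half-ester is 3R; the configuration of 13 is to be secured by correlation before the arms are elaborated.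

Assumption 2: the CuBr complex of (R,S)-Josiphos is taken to show with 20 the facial preference it shows with simple (E)-alk-2-enethioates (3R adducts from MeMgBr); if the sense proves opposite, the (S,R) ligand is used.

Remark: the furan-bearing carbon is not touched after step 8; its descriptor changes (R in 13, S in 14, R in 18 and 19, S from 20 on) only because the CIP ranking of the two arms changes.

**Route**

Step 1
Reactants: 1 2-bromobenzene-1,4-diol
Product: 2 2-bromo-1,4-bis(methoxymethoxy)benzene
Conditions: MOMCl (3 equiv), iPr2NEt (4 equiv), CH2Cl2, 0 °C → rt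
Reagents that add atoms: chloromethyl methyl ether, COCCl
Why: Base-mediated O-alkylation of both phenols with the reactive α-chloro ether (Williamson-type) should give acetal ethers that withstand the organolithium, hydride, alkoxide and organozinc reagents used later.

Step 2
Reactants: 2 2-bromo-1,4-bis(methoxymethoxy)benzene
Product: 4 2-[2,5-bis(methoxymethoxy)phenyl]-4,4,5,5-tetramethyl-1,3,2-dioxaborolane, via aryllithium 3 (not isolated)
Conditions: n-BuLi (1.05 equiv), THF, −78 °C; then 2-isopropoxy-4,4,5,5-tetramethyl-1,3,2-dioxaborolane, −78 °C → rt; then H2O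
Reagents that add atoms: 2-isopropoxy-4,4,5,5-tetramethyl-1,3,2-dioxaborolane, CC(C)OB1OC(C)(C)C(C)(C)O1
Why: Bromine–lithium exchange at −78 °C is faster than ring deprotonation or attack on the acetals, and trapping of the oxygen-stabilised aryllithium with the isopropoxyboronate gives the pinacol boronate directly (lithiation–borylation).

Step 3
Reactants: 4 2-[2,5-bis(methoxymethoxy)phenyl]-4,4,5,5-tetramethyl-1,3,2-dioxaborolane; 5 methyl 5-bromofuran-3-carboxylate
Product: 6 methyl 5-[2,5-bis(methoxymethoxy)phenyl]furan-3-carboxylate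
Conditions: Pd(dppf)Cl2 (3 mol %), K3PO4 (2.5 equiv), 1,4-dioxane/H2O (5:1), 80 °C
Reagents that add atoms: none
Why: Suzuki–Miyaura coupling, in which zerovalent palladium inserts readily into the C–Br bond at the α-position of the furan and the phosphate base activates the boronate while leaving the methyl ester intact.

Step 4
Reactants: 6 methyl 5-[2,5-bis(methoxymethoxy)phenyl]furan-3-carboxylate
Product: 7 {5-[2,5-bis(methoxymethoxy)phenyl]furan-3-yl}methanol
Conditions: iBu2AlH (2.5 equiv), CH2Cl2, −78 → 0 °C; aq. potassium sodium tartrate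
Reagents that add atoms: none
Why: Hydride reduction of the heteroaromatic ester to the primary alcohol with excess iBu2AlH, which leaves the furan and the acetals untouched.

Step 5
Reactants: 7 {5-[2,5-bis(methoxymethoxy)phenyl]furan-3-yl}methanol
Product: 8 5-[2,5-bis(methoxymethoxy)phenyl]furan-3-carbaldehyde
Conditions: MnO2 (10 equiv), CH2Cl2, rt
Reagents that add atoms: none
Why: MnO2 oxidises the furylmethanol, a benzylic-type alcohol, selectively to the aldehyde without over-oxidation.

Step 6
Reactants: 8 5-[2,5-bis(methoxymethoxy)phenyl]furan-3-carbaldehyde; 9 dimethyl malonate (2.5 equiv)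
Product: 11 tetramethyl 2-{5-[2,5-bis(methoxymethoxy)phenyl]furan-3-yl}propane-1,1,3,3-tetracarboxylate, via alkylidene malonate 10 (not isolated)
Conditions: piperidine (0.2 equiv), AcOH (0.2 equiv), toluene, 4 Å MS, 90 °C; then NaOMe (0.3 equiv), MeOH, rt
Reagents that add atoms: none
Why: Knoevenagel condensation to the alkylidene malonate followed by Michael addition of a second malonate anion to this doubly activated acceptor, the classical bis-adduct formation of aromatic aldehydes with malonates.

Step 7
Reactants: 11 tetramethyl 2-{5-[2,5-bis(methoxymethoxy)phenyl]furan-3-yl}propane-1,1,3,3-tetracarboxylate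
Product: 12 dimethyl 3-{5-[2,5-bis(methoxymethoxy)phenyl]furan-3-yl}pentanedioate
Conditions: LiCl (5 equiv), H2O (5 equiv), DMSO, 150 °C
Reagents that add atoms: none
Why: Krapcho dealkoxycarbonylation removes one ester from each malonate unit under neutral conditions that spare the MOM ethers, and the remaining esters lack the geminal activation needed for further loss.

Step 8
Reactants: 12 dimethyl 3-{5-[2,5-bis(methoxymethoxy)phenyl]furan-3-yl}pentanedioate
Product: 13 (3R)-3-{5-[2,5-bis(methoxymethoxy)phenyl]furan-3-yl}-5-methoxy-5-oxopentanoic acid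
Conditions: α-chymotrypsin, potassium phosphate buffer (KH2PO4/K2HPO4, 0.1 M, pH 7.8)/DMSO (85:15), 30 °C; then aq. citric acid to pH 4, EtOAc
Reagents that add atoms: water, O
Why: The catalytic serine of the hydrolase attacks one ester carbonyl of bound 12, methanol leaves, and water hydrolyses the acyl-enzyme to the carboxylate. The closest known reaction is the α-chymotrypsin- or esterase-mediated monohydrolysis of dimethyl 3-arylglutarates. No ring is closed and no skeletal bond is formed. The new stereocentre (C3 of 13, later chain C5) is fixed by the chiral binding site alone: the flat arylfuran must occupy the hydrophobic pocket, which should leave only the pro-S CH2CO2Me arm within reach of the serine. The step needs selection between the two enantiotopic arms and a stop after the first hydrolysis; the first rests on that single binding mode of the one large substituent, the second on the anionic half-ester being a poor substrate.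

Step 9
Reactants: 13 (3R)-3-{5-[2,5-bis(methoxymethoxy)phenyl]furan-3-yl}-5-methoxy-5-oxopentanoic acid
Product: 14 1-(1,3-dioxo-1,3-dihydro-2H-isoindol-2-yl) 5-methyl (3S)-3-{5-[2,5-bis(methoxymethoxy)phenyl]furan-3-yl}pentanedioate
Conditions: N-hydroxyphthalimide (1.1 equiv), N,N'-diisopropylcarbodiimide (1.1 equiv), DMAP (0.1 equiv), CH2Cl2, rt
Reagents that add atoms: N-hydroxyphthalimide, O=C1c2ccccc2C(=O)N1O
Why: Carbodiimide (Steglich-type) esterification of the free acid gives the redox-active ester at room temperature, where the methyl ester arm cannot exchange with the activated arm, so the configuration is kept.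

Step 10
Reactants: 14 1-(1,3-dioxo-1,3-dihydro-2H-isoindol-2-yl) 5-methyl (3S)-3-{5-[2,5-bis(methoxymethoxy)phenyl]furan-3-yl}pentanedioate; 15 1-bromo-2-methylprop-1-ene (2.5 equiv)
Product: 18 methyl (3R)-3-{5-[2,5-bis(methoxymethoxy)phenyl]furan-3-yl}-6-methylhept-5-enoate, via alkenylmagnesium bromide 16 (not isolated), via alkenylzinc chloride 17 (not isolated)
Conditions: 15, Mg, THF, 50 °C; ZnCl2, THF, 0 °C → rt; then 14, NiCl2·glyme (10 mol %), 2,2'-bipyridine (20 mol %), THF/DMF, rt
Reagents that add atoms: none
Why: Nickel-catalysed decarboxylative alkenylation (Negishi-type coupling of a redox-active ester): electron transfer from low-valent nickel to the phthalimide ester releases CO2 and a primary radical that is captured by alkenylnickel and reductively eliminated, and since the radical sits on the CH2 next to the stereocentre and not on it, the configuration is untouched.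

Step 11
Reactants: 18 methyl (3R)-3-{5-[2,5-bis(methoxymethoxy)phenyl]furan-3-yl}-6-methylhept-5-enoate
Product: 19 (3R)-3-{5-[2,5-bis(methoxymethoxy)phenyl]furan-3-yl}-6-methylhept-5-enal
Conditions: iBu2AlH (1.1 equiv), CH2Cl2, −78 °C; MeOH, then aq. potassium sodium tartrate
Reagents that add atoms: none
Why: Partial reduction of the methyl ester with one equivalent of iBu2AlH at −78 °C, where the aluminium hemiacetal persists until the quench, should give the aldehyde, whose β-stereocentre cannot epimerise by enolisation.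

Step 12
Reactants: 19 (3R)-3-{5-[2,5-bis(methoxymethoxy)phenyl]furan-3-yl}-6-methylhept-5-enal
Product: 20 S-ethyl (2E,5S)-5-{5-[2,5-bis(methoxymethoxy)phenyl]furan-3-yl}-8-methylnona-2,7-dienethioate
Conditions: Ph3P=CHC(O)SEt (1.3 equiv), CH2Cl2, rt → 40 °C
Reagents that add atoms: S-ethyl 2-(triphenylphosphoranylidene)ethanethioate, CCSC(=O)C=P(c1ccccc1)(c1ccccc1)c1ccccc1
Why: Wittig olefination with the stabilised thioester ylide should give the (E)-enethioate selectively under neutral conditions.

Step 13
Reactants: 20 S-ethyl (2E,5S)-5-{5-[2,5-bis(methoxymethoxy)phenyl]furan-3-yl}-8-methylnona-2,7-dienethioate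
Product: 21 S-ethyl (3R,5S)-5-{5-[2,5-bis(methoxymethoxy)phenyl]furan-3-yl}-3,8-dimethylnon-7-enethioate
Conditions: CuBr·SMe2 (5 mol %), (R,S)-Josiphos [(R)-1-[(S)-2-(diphenylphosphino)ferrocenyl]ethyldicyclohexylphosphine] (6 mol %), MeMgBr (1.5 equiv), tBuOMe, −75 °C; then MeOH/H2O
Reagents that add atoms: methylmagnesium bromide, C[Mg]Br
Why: Copper-catalysed asymmetric conjugate addition of a Grignard reagent to an α,β-unsaturated thioester, in which the chiral CuBr–diphosphine complex and not the remote C5 centre selects the C3 face (catalyst control, as in 1,3-dimethyl deoxypropionate arrays), the thioester being reactive enough for 1,4-addition at −75 °C yet resistant to 1,2-attack.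

Step 14
Reactants: 21 S-ethyl (3R,5S)-5-{5-[2,5-bis(methoxymethoxy)phenyl]furan-3-yl}-3,8-dimethylnon-7-enethioate
Product: 22 (3R,5S)-5-{5-[2,5-bis(methoxymethoxy)phenyl]furan-3-yl}-3,8-dimethylnon-7-enoic acid
Conditions: LiOH·H2O (3 equiv), THF/H2O (3:1), rt; then 0.5 M HCl to pH 4, 0 °C
Reagents that add atoms: lithium hydroxide, [Li+].[OH-]
Why: Saponification of the thioester, which is far more labile than an oxo-ester, proceeds with hydroxide at room temperature and does not affect C3, which is β to the carbonyl.

Step 15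
Reactants: 22 (3R,5S)-5-{5-[2,5-bis(methoxymethoxy)phenyl]furan-3-yl}-3,8-dimethylnon-7-enoic acid
Product: 23 (3R,5S)-5-[5-(2,5-dihydroxyphenyl)furan-3-yl]-3,8-dimethylnon-7-enoic acid
Conditions: TMSOTf (6 equiv), 2,2'-bipyridyl (9 equiv), degassed CH3CN, 0 °C → rt, Ar; then H2O, rt
Reagents that add atoms: none
Why: Aromatic MOM ethers are converted by TMSOTf/2,2'-bipyridyl to aryl silyl ethers while the bipyridyl traps the methoxymethyl cation and buffers the medium, and water then frees the phenols and the acid, so that no strong protic acid meets the trisubstituted alkene or the furan.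

**Compound list**

1 | 2-bromobenzene-1,4-diol | Oc1ccc(O)c(Br)c1 | starting material
2 | 2-bromo-1,4-bis(methoxymethoxy)benzene | COCOc1ccc(OCOC)c(Br)c1 | intermediate
3 | [2,5-bis(methoxymethoxy)phenyl]lithium | [Li]c1cc(OCOC)ccc1OCOC | intermediate
4 | 2-[2,5-bis(methoxymethoxy)phenyl]-4,4,5,5-tetramethyl-1,3,2-dioxaborolane | COCOc1ccc(OCOC)c(B2OC(C)(C)C(C)(C)O2)c1 | intermediate
5 | methyl 5-bromofuran-3-carboxylate | COC(=O)c1coc(Br)c1 | starting material
6 | methyl 5-[2,5-bis(methoxymethoxy)phenyl]furan-3-carboxylate | COC(=O)c1coc(-c2cc(OCOC)ccc2OCOC)c1 | intermediate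
7 | {5-[2,5-bis(methoxymethoxy)phenyl]furan-3-yl}methanol | OCc1coc(-c2cc(OCOC)ccc2OCOC)c1 | intermediate
8 | 5-[2,5-bis(methoxymethoxy)phenyl]furan-3-carbaldehyde | O=Cc1coc(-c2cc(OCOC)ccc2OCOC)c1 | intermediate
9 | dimethyl malonate | COC(=O)CC(=O)OC | starting material
10 | dimethyl 2-({5-[2,5-bis(methoxymethoxy)phenyl]furan-3-yl}methylidene)propanedioate | COC(=O)C(=Cc1coc(-c2cc(OCOC)ccc2OCOC)c1)C(=O)OC | intermediate
11 | tetramethyl 2-{5-[2,5-bis(methoxymethoxy)phenyl]furan-3-yl}propane-1,1,3,3-tetracarboxylate | COC(=O)C(C(=O)OC)C(C(C(=O)OC)C(=O)OC)c1coc(-c2cc(OCOC)ccc2OCOC)c1 | intermediate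
12 | dimethyl 3-{5-[2,5-bis(methoxymethoxy)phenyl]furan-3-yl}pentanedioate | COC(=O)CC(CC(=O)OC)c1coc(-c2cc(OCOC)ccc2OCOC)c1 | intermediate
13 | (3R)-3-{5-[2,5-bis(methoxymethoxy)phenyl]furan-3-yl}-5-methoxy-5-oxopentanoic acid | OC(=O)C[C@H](CC(=O)OC)c1coc(-c2cc(OCOC)ccc2OCOC)c1 | intermediate
14 | 1-(1,3-dioxo-1,3-dihydro-2H-isoindol-2-yl) 5-methyl (3S)-3-{5-[2,5-bis(methoxymethoxy)phenyl]furan-3-yl}pentanedioate | O=C(C[C@H](CC(=O)OC)c1coc(-c2cc(OCOC)ccc2OCOC)c1)ON1C(=O)c2ccccc2C1=O | intermediate
15 | 1-bromo-2-methylprop-1-ene | CC(C)=CBr | starting material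
16 | bromo(2-methylprop-1-en-1-yl)magnesium | CC(C)=C[Mg]Br | intermediate
17 | chloro(2-methylprop-1-en-1-yl)zinc | CC(C)=C[Zn]Cl | intermediate
18 | methyl (3R)-3-{5-[2,5-bis(methoxymethoxy)phenyl]furan-3-yl}-6-methylhept-5-enoate | COC(=O)C[C@@H](CC=C(C)C)c1coc(-c2cc(OCOC)ccc2OCOC)c1 | intermediate
19 | (3R)-3-{5-[2,5-bis(methoxymethoxy)phenyl]furan-3-yl}-6-methylhept-5-enal | O=CC[C@@H](CC=C(C)C)c1coc(-c2cc(OCOC)ccc2OCOC)c1 | intermediate
20 | S-ethyl (2E,5S)-5-{5-[2,5-bis(methoxymethoxy)phenyl]furan-3-yl}-8-methylnona-2,7-dienethioate | CCSC(=O)/C=C/C[C@@H](CC=C(C)C)c1coc(-c2cc(OCOC)ccc2OCOC)c1 | intermediate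
21 | S-ethyl (3R,5S)-5-{5-[2,5-bis(methoxymethoxy)phenyl]furan-3-yl}-3,8-dimethylnon-7-enethioate | CCSC(=O)C[C@H](C)C[C@@H](CC=C(C)C)c1coc(-c2cc(OCOC)ccc2OCOC)c1 | intermediate
22 | (3R,5S)-5-{5-[2,5-bis(methoxymethoxy)phenyl]furan-3-yl}-3,8-dimethylnon-7-enoic acid | OC(=O)C[C@H](C)C[C@@H](CC=C(C)C)c1coc(-c2cc(OCOC)ccc2OCOC)c1 | intermediate
23 | (3R,5S)-5-[5-(2,5-dihydroxyphenyl)furan-3-yl]-3,8-dimethylnon-7-enoic acid | CC(C)=CC[C@H](C[C@@H](C)CC(=O)O)c1coc(-c2cc(O)ccc2O)c1 | target

**Step count**

Total step count: 15. Longest linear sequence: 15 steps (1 to 23); 5, 9 and 15 are bought and enter at steps 3, 6 and 10.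

**Steps most likely to fail**

Step 8 (key step). The bulky, poorly soluble diester may bind too weakly in the active site for useful turnover, or the enzyme may discriminate poorly between the two enantiotopic arms or prefer the other one. The fallback sets out from 12 and replaces the enzyme by organocatalytic opening of the meso anhydride. Both esters are saponified (LiOH, THF/H2O, rt) to 3-{5-[2,5-bis(methoxymethoxy)phenyl]furan-3-yl}pentanedioic acid F1. This is dehydrated with acetic anhydride at 60 °C to 4-{5-[2,5-bis(methoxymethoxy)phenyl]furan-3-yl}oxane-2,6-dione F2. F2 is opened with methanol (10 equiv) in tBuOMe at −20 °C in the presence of a cinchona-alkaloid-derived bifunctional sulfonamide or thiourea catalyst (10 mol %). The quinine- and quinidine-derived catalysts attack opposite carbonyl groups, so the one that leaves the free acid on the pro-S arm is used. The fallback returns to the route at 13.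

Step 10. The primary radical may be reduced before nickel captures it (hydrodecarboxylation), the alkenylzinc reagent may homocouple, or the radical may undergo a 1,2-furyl shift. The fallback sets out from 13, avoids radicals and keeps the carboxyl carbon as C7. Borane (BH3·SMe2, THF, 0 °C) reduces the acid but not the ester to methyl (3R)-3-{5-[2,5-bis(methoxymethoxy)phenyl]furan-3-yl}-5-hydroxypentanoate F3. Swern oxidation at −78 °C gives methyl (3R)-3-{5-[2,5-bis(methoxymethoxy)phenyl]furan-3-yl}-5-oxopentanoate F4. Wittig reaction of F4 with isopropylidenetriphenylphosphorane (from isopropyltriphenylphosphonium iodide and n-BuLi, THF, −78 → 0 °C) installs the trisubstituted alkene. The fallback returns to the route at 18.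

Step 13. Face selection at C3 may be eroded if the preference of the catalyst and the resident C5 centre oppose each other, and 1,2-addition may compete. The fallback sets out from 19 and relies on a covalently bound auxiliary. Horner–Wadsworth–Emmons reaction with diethyl {2-oxo-2-[(4S)-2-oxo-4-phenyl-1,3-oxazolidin-3-yl]ethyl}phosphonate (LiCl, iPr2NEt, CH3CN, rt) gives (4S)-3-[(2E,5S)-5-{5-[2,5-bis(methoxymethoxy)phenyl]furan-3-yl}-8-methylnona-2,7-dienoyl]-4-phenyl-1,3-oxazolidin-2-one F5. MeMgBr with stoichiometric CuBr·SMe2 (THF/Me2S, −78 → −20 °C) adds methyl to the chelated syn-s-cis imide on the face away from the 4-phenyl group. This should give (4S)-3-[(3R,5S)-5-{5-[2,5-bis(methoxymethoxy)phenyl]furan-3-yl}-3,8-dimethylnon-7-enoyl]-4-phenyl-1,3-oxazolidin-2-one F6. Cleavage with LiOH/H2O2 (THF/H2O, 0 °C) releases the acid and the auxiliary. The fallback returns to the route at 22.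

Further compounds
F1 | step 8 | 3-{5-[2,5-bis(methoxymethoxy)phenyl]furan-3-yl}pentanedioic acid | OC(=O)CC(CC(=O)O)c1coc(-c2cc(OCOC)ccc2OCOC)c1
F2 | step 8 | 4-{5-[2,5-bis(methoxymethoxy)phenyl]furan-3-yl}oxane-2,6-dione | O=C1CC(CC(=O)O1)c1coc(-c2cc(OCOC)ccc2OCOC)c1
F3 | step 10 | methyl (3R)-3-{5-[2,5-bis(methoxymethoxy)phenyl]furan-3-yl}-5-hydroxypentanoate | COC(=O)C[C@@H](CCO)c1coc(-c2cc(OCOC)ccc2OCOC)c1
F4 | step 10 | methyl (3R)-3-{5-[2,5-bis(methoxymethoxy)phenyl]furan-3-yl}-5-oxopentanoate | COC(=O)C[C@@H](CC=O)c1coc(-c2cc(OCOC)ccc2OCOC)c1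
F5 | step 13 | (4S)-3-[(2E,5S)-5-{5-[2,5-bis(methoxymethoxy)phenyl]furan-3-yl}-8-methylnona-2,7-dienoyl]-4-phenyl-1,3-oxazolidin-2-one | O=C(/C=C/C[C@@H](CC=C(C)C)c1coc(-c2cc(OCOC)ccc2OCOC)c1)N1C(=O)OC[C@@H]1c1ccccc1
F6 | step 13 | (4S)-3-[(3R,5S)-5-{5-[2,5-bis(methoxymethoxy)phenyl]furan-3-yl}-3,8-dimethylnon-7-enoyl]-4-phenyl-1,3-oxazolidin-2-one | O=C(C[C@H](C)C[C@@H](CC=C(C)C)c1coc(-c2cc(OCOC)ccc2OCOC)c1)N1C(=O)OC[C@@H]1c1ccccc1
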